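**Retrosynthetic overview**
1. Target 20 ⇐ 19 (isobutyrylation) ⇐ ten-membered hydroxy-diketone 18 (chelation-controlled methyl addition to the C10 ketone).
2. 18 ⇐ bicyclic lactone 16 by ozonolysis of its tetrasubstituted ring-fusion alkene; the ten-membered ring is formed last, by cutting the bond that was the fusion bond of an arene.
3. 16 ⇐ 13 ⇐ 10: lactone ring by Pd cyclocarbonylation of a trans-ethynyl carbinol, itself from acetylide opening of an epoxy alcohol.
4. 10 ⇐ quinone monoketal 8 (asymmetric epoxidation, CBS reduction); 8 ⇐ phenol 6 by oxidative dearomatisation (key step): the benzene ring becomes the fully substituted six-membered ring A.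
5. 6 ⇐ 1-tetralone (C–H hydroxylation, MeMgBr/dehydration, asymmetric hydrogenation). Ring order: ring A functionalised on the bicyclic template, then the lactone ring, then the ten-membered ring.

Assumption: the SMILES is taken as drawn (the 2-methylbutanoate is R); locants in each step follow the systematic name of that step's product; the ligand enantiomer in step 3 is chosen to deliver the drawn configuration; the sense of induction of the chiral catalyst in step 5 is assumed, and the antipodal catalyst is used if it proves opposite.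

**Route**

Step 1
Reactants: 1 3,4-dihydronaphthalen-1(2H)-one (1-tetralone)
Product: 3 8-hydroxy-3,4-dihydronaphthalen-1(2H)-one, via aryl trifluoroacetate 2 (not isolated)
Conditions: Pd(OAc)2 (5 mol%), PhI(OCOCF3)2 (1.5 equiv), CF3CO2H/(CF3CO)2O 9:1, 50 °C; then aq. NaHCO3, MeOH
Reagents that add atoms: [bis(trifluoroacetoxy)iodo]benzene, O=C(O[I](OC(=O)C(F)(F)F)c1ccccc1)C(F)(F)F
Why: Ketone-directed ortho C–H oxygenation through a five-membered palladacycle at C8 (oxidation by the hypervalent iodine reagent, then C–O reductive elimination), the trifluoroacetate 2 being hydrolysed on work-up; no stereocentre is formed.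

Step 2
Reactants: 3 8-hydroxy-3,4-dihydronaphthalen-1(2H)-one
Product: 5 8-methyl-5,6-dihydronaphthalen-1-ol, via tertiary benzylic alcohol 4 (not isolated)
Conditions: MeMgBr (3 equiv), THF, 0 → 20 °C; then 2 M HCl, 20 °C
Reagents that add atoms: methylmagnesium bromide, C[Mg]Br
Why: Grignard 1,2-addition to the ketone (the first equivalent deprotonates the phenol) followed by acid-promoted E1 dehydration of 4 to the conjugated endocyclic alkene; no stereocentre yet.

Step 3
Reactants: 5 8-methyl-5,6-dihydronaphthalen-1-ol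
Product: 6 (8R)-8-methyl-5,6,7,8-tetrahydronaphthalen-1-ol
Conditions: H2 (50 bar), [Ir(cod)(tBu-PHOX)][B(C6H3(CF3)2)4] (1 mol%, the enantiomer that gives (8R)-6), CH2Cl2, 25 °C
Reagents that add atoms: none
Why: Iridium/P,N-ligand asymmetric hydrogenation of a trisubstituted cyclic styrene (Pfaltz type), in which the catalyst selects the alkene face and sets the benzylic C8 centre as R.

Step 4
Reactants: 6 (8R)-8-methyl-5,6,7,8-tetrahydronaphthalen-1-ol
Product: 8 (8R)-4,4-dimethoxy-8-methyl-5,6,7,8-tetrahydronaphthalen-1(4H)-one, via 4-methoxyphenol 7 (not isolated)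
Conditions: PhI(OAc)2 (2.2 equiv), MeOH, 0 → 20 °C
Reagents that add atoms: methanol, CO
Why: Oxidative dearomatisation by a hypervalent iodine reagent (key step): para attack of MeOH on the O-iodinated phenol gives 7, and a second oxidation–methanolysis converts the benzene ring into a cross-conjugated dienone whose C1 ketone and C4 ketal are differentiated and whose C4a=C8a bond is kept as the latent diketone; C8 is untouched.

Step 5
Reactants: 8 (8R)-4,4-dimethoxy-8-methyl-5,6,7,8-tetrahydronaphthalen-1(4H)-one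
Product: 9 (2R,3S,8R)-2,3-epoxy-4,4-dimethoxy-8-methyl-2,3,5,6,7,8-hexahydronaphthalen-1(4H)-one
Conditions: tBuOOH (2 equiv), N-benzylcinchonidinium chloride (10 mol%), aq. NaOH, toluene, 0 °C
Reagents that add atoms: tert-butyl hydroperoxide, CC(C)(C)OO
Why: Weitz–Scheffer nucleophilic epoxidation under chiral phase-transfer catalysis, in which only the disubstituted C2=C3 enone bond is attacked (the tetrasubstituted C4a=C8a bond is inert) and the chiral cation directs tBuOO− to the face that gives 2R,3S, anti to the C8 methyl; any minor face isomer is a separable diastereomer because C8 is already fixed.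

Step 6
Reactants: 9 (2R,3S,8R)-2,3-epoxy-4,4-dimethoxy-8-methyl-2,3,5,6,7,8-hexahydronaphthalen-1(4H)-one
Product: 10 (1S,2S,3S,8R)-2,3-epoxy-4,4-dimethoxy-8-methyl-1,2,3,4,5,6,7,8-octahydronaphthalen-1-ol
Conditions: (S)-2-methyl-CBS-oxazaborolidine (0.2 equiv), BH3·SMe2 (0.7 equiv), THF, −30 °C
Reagents that add atoms: none
Why: Corey–Bakshi–Shibata reduction in which the catalyst (large group the C8a alkene carbon, small group the epoxide carbon) delivers hydride anti to the epoxide oxygen, in line with the Felkin–Anh preference of α,β-epoxy ketones, giving the cis-epoxy alcohol (1S).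

Step 7
Reactants: 10 (1S,2S,3S,8R)-2,3-epoxy-4,4-dimethoxy-8-methyl-1,2,3,4,5,6,7,8-octahydronaphthalen-1-ol
Product: 11 (1R,2R,3S,8R)-2-ethynyl-4,4-dimethoxy-8-methyl-1,2,3,4,5,6,7,8-octahydronaphthalene-1,3-diol
Conditions: LiC≡CH·H2NCH2CH2NH2 (5 equiv), DMSO, 25 °C
Reagents that add atoms: lithium acetylide–ethylenediamine complex, [Li]C#C.NCCN
Why: SN2 epoxide opening by acetylide at C2, because C3 is neopentyl-like next to the ketal carbon; inversion at C2 puts the ethynyl group trans to both flanking oxygens, C3 keeps the epoxide oxygen, and the cis alkoxide cannot undergo Payne rearrangement.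

Step 8
Reactants: 11 (1R,2R,3S,8R)-2-ethynyl-4,4-dimethoxy-8-methyl-1,2,3,4,5,6,7,8-octahydronaphthalene-1,3-diol; 12 (2R)-2-methylbutanoic acid
Product: 13 (1R,2S,3S,8R)-2-ethynyl-3-hydroxy-4,4-dimethoxy-8-methyl-1,2,3,4,5,6,7,8-octahydronaphthalen-1-yl (2R)-2-methylbutanoate
Conditions: 12 (1.05 equiv), DCC (1.1 equiv), DMAP (10 mol%), CH2Cl2, −20 °C
Reagents that add atoms: none
Why: Steglich esterification under kinetic control, the allylic C1 hydroxyl reacting in preference to the C3 hydroxyl that is flanked by the quaternary ketal carbon; no ring stereocentre changes and the acid centre is not epimerised at this temperature.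

Step 9
Reactants: 13 (1R,2S,3S,8R)-2-ethynyl-3-hydroxy-4,4-dimethoxy-8-methyl-1,2,3,4,5,6,7,8-octahydronaphthalen-1-yl (2R)-2-methylbutanoate
Product: 15 (3aR,4R,5R,9aS)-5-methyl-3-methylidene-2,9-dioxo-2,3,3a,4,5,6,7,8,9,9a-decahydronaphtho[2,3-b]furan-4-yl (2R)-2-methylbutanoate, via lactone ketal 14 (not isolated)
Conditions: PdI2 (5 mol%), PBu3 (10 mol%), CO (7 atm), MeCN, 60 °C; then 1 M HCl, THF, 20 °C
Reagents that add atoms: carbon monoxide, [C-]#[O+]; water, O
Why: Pd-catalysed cyclocarbonylation of a homopropargylic alcohol (Norton type, alkoxycarbonyl–palladium adding cis across the alkyne with CO on the internal carbon) closes the trans-fused α-methylene-γ-butyrolactone with retention at C3a and C9a, and the aqueous acid then hydrolyses the allylic dimethyl ketal to the enone.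

Step 10
Reactants: 15 (3aR,4R,5R,9aS)-5-methyl-3-methylidene-2,9-dioxo-2,3,3a,4,5,6,7,8,9,9a-decahydronaphtho[2,3-b]furan-4-yl (2R)-2-methylbutanoate
Product: 16 (3aR,4R,5R,9S,9aS)-9-hydroxy-5-methyl-3-methylidene-2-oxo-2,3,3a,4,5,6,7,8,9,9a-decahydronaphtho[2,3-b]furan-4-yl (2R)-2-methylbutanoate
Conditions: NaBH4, CeCl3·7H2O, MeOH, −78 °C
Reagents that add atoms: none
Why: Luche 1,2-reduction of the enone: with ring A locked by the trans-fused lactone, axial hydride attack gives the equatorial C9 alcohol trans to the C9a oxygen (9S), and CeCl3 suppresses conjugate reduction of the methylene lactone.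

Step 11
Reactants: 16 (3aR,4R,5R,9S,9aS)-9-hydroxy-5-methyl-3-methylidene-2-oxo-2,3,3a,4,5,6,7,8,9,9a-decahydronaphtho[2,3-b]furan-4-yl (2R)-2-methylbutanoate
Product: 18 (3aS,4R,6R,11R,11aS)-11-hydroxy-6-methyl-3-methylidene-2,5,10-trioxododecahydrocyclodeca[b]furan-4-yl (2R)-2-methylbutanoate, via ozonide 17 (not isolated)
Conditions: O3 (1.0 equiv, Sudan red 7B endpoint), CH2Cl2, −78 °C; then PPh3, −78 → 20 °C
Reagents that add atoms: ozone, [O-][O+]=O
Why: Criegee ozonolysis of the electron-rich tetrasubstituted ring-fusion alkene, which reacts much faster than the conjugated exocyclic methylene, and reduction of ozonide 17 opens the bicycle to the ten-membered 1,6-diketone without touching any stereocentre.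

Step 12
Reactants: 18 (3aS,4R,6R,11R,11aS)-11-hydroxy-6-methyl-3-methylidene-2,5,10-trioxododecahydrocyclodeca[b]furan-4-yl (2R)-2-methylbutanoate
Product: 19 (3aS,4R,6R,10S,11R,11aS)-10,11-dihydroxy-6,10-dimethyl-3-methylidene-2,5-dioxododecahydrocyclodeca[b]furan-4-yl (2R)-2-methylbutanoate
Conditions: MeTi(OiPr)3 (3 equiv), THF, −40 → 0 °C; aq. NH4F
Reagents that add atoms: methyltitanium triisopropoxide, C[Ti](OC(C)C)(OC(C)C)OC(C)C
Why: Chelation-controlled organotitanium addition (Reetz type): the C11 hydroxyl exchanges onto titanium, which activates only the adjacent C10 ketone and delivers methyl from the ring periphery on the side of H-11 (Cram chelate), giving the 10S carbinol with the two oxygens syn, while the hindered C5 ketone, the esters and the enoate do not react with this reagent.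

Step 13
Reactants: 19 (3aS,4R,6R,10S,11R,11aS)-10,11-dihydroxy-6,10-dimethyl-3-methylidene-2,5-dioxododecahydrocyclodeca[b]furan-4-yl (2R)-2-methylbutanoate
Product: 20 (3aS,4R,6R,10S,11R,11aS)-10-hydroxy-6,10-dimethyl-3-methylidene-11-[(2-methylpropanoyl)oxy]-2,5-dioxododecahydrocyclodeca[b]furan-4-yl (2R)-2-methylbutanoate
Conditions: (iPrCO)2O (1.5 equiv), pyridine, DMAP (5 mol%), CH2Cl2, 0 °C
Reagents that add atoms: isobutyric anhydride, CC(C)C(=O)OC(=O)C(C)C
Why: DMAP-catalysed acylation of the secondary C11 hydroxyl, the tertiary C10 hydroxyl being too hindered to react, which gives the target.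

**Compound list**
1 | 3,4-dihydronaphthalen-1(2H)-one (1-tetralone) | O=C1CCCc2ccccc12 | starting material
2 | 8-oxo-5,6,7,8-tetrahydronaphthalen-1-yl trifluoroacetate | O=C1CCCc2cccc(OC(=O)C(F)(F)F)c12 | intermediate
3 | 8-hydroxy-3,4-dihydronaphthalen-1(2H)-one | O=C1CCCc2cccc(O)c12 | intermediate
4 | 1-methyl-1,2,3,4-tetrahydronaphthalene-1,8-diol (racemic) | CC1(O)CCCc2cccc(O)c12 | intermediate
5 | 8-methyl-5,6-dihydronaphthalen-1-ol | CC1=CCCc2cccc(O)c12 | intermediate
6 | (8R)-8-methyl-5,6,7,8-tetrahydronaphthalen-1-ol | C[C@@H]1CCCc2cccc(O)c12 | intermediate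
7 | (8R)-4-methoxy-8-methyl-5,6,7,8-tetrahydronaphthalen-1-ol | C[C@@H]1CCCc2c(OC)ccc(O)c12 | intermediate
8 | (8R)-4,4-dimethoxy-8-methyl-5,6,7,8-tetrahydronaphthalen-1(4H)-one | C[C@@H]1CCCC2=C1C(=O)C=CC2(OC)OC | intermediate
9 | (2R,3S,8R)-2,3-epoxy-4,4-dimethoxy-8-methyl-2,3,5,6,7,8-hexahydronaphthalen-1(4H)-one | C[C@@H]1CCCC2=C1C(=O)[C@@H]3O[C@@H]3C2(OC)OC | intermediate
10 | (1S,2S,3S,8R)-2,3-epoxy-4,4-dimethoxy-8-methyl-1,2,3,4,5,6,7,8-octahydronaphthalen-1-ol | C[C@@H]1CCCC2=C1[C@H](O)[C@@H]3O[C@@H]3C2(OC)OC | intermediate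
11 | (1R,2R,3S,8R)-2-ethynyl-4,4-dimethoxy-8-methyl-1,2,3,4,5,6,7,8-octahydronaphthalene-1,3-diol | C[C@@H]1CCCC2=C1[C@H](O)[C@@H](C#C)[C@H](O)C2(OC)OC | intermediate
12 | (2R)-2-methylbutanoic acid | CC[C@@H](C)C(=O)O | starting material
13 | (1R,2S,3S,8R)-2-ethynyl-3-hydroxy-4,4-dimethoxy-8-methyl-1,2,3,4,5,6,7,8-octahydronaphthalen-1-yl (2R)-2-methylbutanoate | C[C@@H]1CCCC2=C1[C@H](OC(=O)[C@H](C)CC)[C@@H](C#C)[C@H](O)C2(OC)OC | intermediate
14 | (3aR,4R,5R,9aS)-9,9-dimethoxy-5-methyl-3-methylidene-2-oxo-2,3,3a,4,5,6,7,8,9,9a-decahydronaphtho[2,3-b]furan-4-yl (2R)-2-methylbutanoate | C[C@@H]1CCCC2=C1[C@H](OC(=O)[C@H](C)CC)[C@H]3C(=C)C(=O)O[C@@H]3C2(OC)OC | intermediate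
15 | (3aR,4R,5R,9aS)-5-methyl-3-methylidene-2,9-dioxo-2,3,3a,4,5,6,7,8,9,9a-decahydronaphtho[2,3-b]furan-4-yl (2R)-2-methylbutanoate | C[C@@H]1CCCC2=C1[C@H](OC(=O)[C@H](C)CC)[C@H]3C(=C)C(=O)O[C@@H]3C2=O | intermediate
16 | (3aR,4R,5R,9S,9aS)-9-hydroxy-5-methyl-3-methylidene-2-oxo-2,3,3a,4,5,6,7,8,9,9a-decahydronaphtho[2,3-b]furan-4-yl (2R)-2-methylbutanoate | C[C@@H]1CCCC2=C1[C@H](OC(=O)[C@H](C)CC)[C@H]3C(=C)C(=O)O[C@@H]3[C@H]2O | intermediate
17 | secondary ozonide of 16: 1,2,4-trioxolane spanning the former C4a=C8a bond (one of two bridge epimers shown; both are reduced to 18) | C=C1C(=O)O[C@H]2[C@H]1[C@@H](OC(=O)[C@H](C)CC)[C@]3(OO4)[C@H](C)CCC[C@@]4(O3)[C@@H]2O | intermediate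
18 | (3aS,4R,6R,11R,11aS)-11-hydroxy-6-methyl-3-methylidene-2,5,10-trioxododecahydrocyclodeca[b]furan-4-yl (2R)-2-methylbutanoate | C=C1C(=O)O[C@H]2[C@H]1[C@@H](OC(=O)[C@H](C)CC)C(=O)[C@H](C)CCCC(=O)[C@@H]2O | intermediate
19 | (3aS,4R,6R,10S,11R,11aS)-10,11-dihydroxy-6,10-dimethyl-3-methylidene-2,5-dioxododecahydrocyclodeca[b]furan-4-yl (2R)-2-methylbutanoate | C=C1C(=O)O[C@H]2[C@H]1[C@@H](OC(=O)[C@H](C)CC)C(=O)[C@H](C)CCC[C@](C)(O)[C@@H]2O | intermediate
20 | (3aS,4R,6R,10S,11R,11aS)-10-hydroxy-6,10-dimethyl-3-methylidene-11-[(2-methylpropanoyl)oxy]-2,5-dioxododecahydrocyclodeca[b]furan-4-yl (2R)-2-methylbutanoate (CNP0071420.1) | C=C1C(=O)O[C@H]2[C@H]1[C@@H](OC(=O)[C@H](C)CC)C(=O)[C@H](C)CCC[C@](C)(O)[C@@H]2OC(=O)C(C)C | target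

**Step count and risks**
Total steps: 13. Longest linear sequence: 13 (1 → 20); acid 12 is bought.

Step 6 is the most exposed. The hydride must arrive anti to the epoxide but syn to the C8 methyl, which sits pseudoaxial to avoid the C1 carbonyl, so reagent control may be eroded.

Step 8 depends on discriminating two secondary hydroxyls, and a mixture of C1 ester, C3 ester and diester is possible. The fallback sets out from 10, where the C1 hydroxyl is the only one. Esterification with 12 (DCC, DMAP) gives (1S,2S,3S,8R)-2,3-epoxy-4,4-dimethoxy-8-methyl-1,2,3,4,5,6,7,8-octahydronaphthalen-1-yl (2R)-2-methylbutanoate F1. The epoxide of F1 is then opened at C2 with Me2AlC≡CH (toluene, 0 °C), an alkynyl donor that spares the hindered ester, and the route is rejoined at 13.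

Step 12 may be upset by transannular hemiketal formation between the C11 hydroxyl and the C5 ketone, which would weaken the chelate that controls both site and face. The fallback sets out from 16 and puts the ester on first. Isobutyric anhydride/DMAP gives (3aR,4R,5R,9S,9aS)-5-methyl-3-methylidene-9-[(2-methylpropanoyl)oxy]-2-oxo-2,3,3a,4,5,6,7,8,9,9a-decahydronaphtho[2,3-b]furan-4-yl (2R)-2-methylbutanoate F2. Ozonolysis as in step 11 gives (3aS,4R,6R,11R,11aS)-6-methyl-3-methylidene-11-[(2-methylpropanoyl)oxy]-2,5,10-trioxododecahydrocyclodeca[b]furan-4-yl (2R)-2-methylbutanoate F3. MeTiCl3 (CH2Cl2, −78 °C), which tolerates esters and the enoate, then adds to the less hindered C10 ketone from the ring periphery and gives 20 directly; the C10 configuration from this peripheral attack would have to be confirmed.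

**Further compounds**
F1 | step 8 | (1S,2S,3S,8R)-2,3-epoxy-4,4-dimethoxy-8-methyl-1,2,3,4,5,6,7,8-octahydronaphthalen-1-yl (2R)-2-methylbutanoate | C[C@@H]1CCCC2=C1[C@H](OC(=O)[C@H](C)CC)[C@@H]3O[C@@H]3C2(OC)OC
F2 | step 12 | (3aR,4R,5R,9S,9aS)-5-methyl-3-methylidene-9-[(2-methylpropanoyl)oxy]-2-oxo-2,3,3a,4,5,6,7,8,9,9a-decahydronaphtho[2,3-b]furan-4-yl (2R)-2-methylbutanoate | C[C@@H]1CCCC2=C1[C@H](OC(=O)[C@H](C)CC)[C@H]3C(=C)C(=O)O[C@@H]3[C@H]2OC(=O)C(C)C
F3 | step 12 | (3aS,4R,6R,11R,11aS)-6-methyl-3-methylidene-11-[(2-methylpropanoyl)oxy]-2,5,10-trioxododecahydrocyclodeca[b]furan-4-yl (2R)-2-methylbutanoate | C=C1C(=O)O[C@H]2[C@H]1[C@@H](OC(=O)[C@H](C)CC)C(=O)[C@H](C)CCCC(=O)[C@@H]2OC(=O)C(C)C
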